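The ring C dihydropyranone is disconnected across C2–C3 and O1–C8a, so that the ring B aldehyde supplies C2 together with the ring oxygen O1. The feature exploited is the vinylogous ester O1–C8a=C4a–C4=O shared by rings A and C: a ring A acetophenone carrying fluorine at C8a is at once a C3 nucleophile (as its enol silane) and a C8a electrophile. In one flask an enantioselective Mukaiyama aldol addition forms C2–C3 and sets the only stereocentre, and fluoride-triggered desilylation lets the C2 oxygen displace the C8a fluorine (SNAr). This is a benzo-fused counterpart of the aldol–dihydropyranone annulation of Danishefsky-type dienes. Global MOM removal then gives the target.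

Key step: step 9

Assumption: the L-tryptophan-derived N-tosyl B-butyl oxazaborolidinone is taken to direct enol silanes to the Re face of aryl aldehydes, so the D-tryptophan-derived (R)-catalyst is specified for the Si-face addition that gives (2S); if the sense proved opposite, the antipode would be used.

Flavanone numbering is used throughout (O1, C2, C3, C4, C4a, C5–C8, C8a; ring A = benzo ring, ring B = 2-aryl group, ring C = pyranone). MOM = methoxymethyl.

**Ring A fragment**

Step 1
Reactants: 1 5-fluorobenzene-1,3-diol; 2 chloromethyl methyl ether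
Product: 3 1-fluoro-3,5-bis(methoxymethoxy)benzene
Conditions: NaH (2.4 equiv), DMF, 0 °C; MOMCl (2.4 equiv), 0 °C → rt
Reagents that add atoms: chloromethyl methyl ether (2), COCCl
Why: Williamson-type O-alkylation of both phenoxides gives the bis-MOM ether, which tolerates the later amide-base, fluoride and Lewis-acid steps and is removed by acid at the end.

Step 2
Reactants: 3 1-fluoro-3,5-bis(methoxymethoxy)benzene; 4 1-bromo-3-methylbut-2-ene (prenyl bromide)
Product: 5 1-fluoro-3,5-bis(methoxymethoxy)-2-(3-methylbut-2-en-1-yl)benzene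
Conditions: LDA (1.1 equiv), THF, −78 °C; CuBr·SMe2 (20 mol%), prenyl bromide (1.3 equiv), −78 → −30 °C
Reagents that add atoms: 1-bromo-3-methylbut-2-ene (4), CC(C)=CCBr
Why: Acidity-controlled ortho-metalation, in which the amide base should remove only a ring hydrogen flanked by fluorine and a MOM ether (the site between the two MOM ethers is too weakly acidic), followed by copper-catalysed allylic substitution at the unhindered primary carbon of prenyl bromide to give the linear prenyl arene.

Step 3
Reactants: 5 1-fluoro-3,5-bis(methoxymethoxy)-2-(3-methylbut-2-en-1-yl)benzene; 6 N-methoxy-N-methylacetamide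
Product: 7 1-[2-fluoro-4,6-bis(methoxymethoxy)-3-(3-methylbut-2-en-1-yl)phenyl]ethan-1-one
Conditions: LDA (1.2 equiv), THF, −78 °C; N-methoxy-N-methylacetamide (1.5 equiv), −78 → −40 °C; aq NH4Cl
Reagents that add atoms: N-methoxy-N-methylacetamide (6), CC(=O)N(C)OC
Why: A second ortho-lithiation at the only remaining fluorine-flanked ring position and Weinreb ketone synthesis, whose chelated tetrahedral adduct prevents over-addition, place the acetyl group next to fluorine.

Step 4
Reactants: 7 1-[2-fluoro-4,6-bis(methoxymethoxy)-3-(3-methylbut-2-en-1-yl)phenyl]ethan-1-one; 8 chlorotrimethylsilane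
Product: 9 ({1-[2-fluoro-4,6-bis(methoxymethoxy)-3-(3-methylbut-2-en-1-yl)phenyl]ethenyl}oxy)trimethylsilane
Conditions: LiHMDS (1.1 equiv), THF, −78 °C; Me3SiCl (1.3 equiv), −78 → 0 °C; pentane, filtration, used crude
Reagents that add atoms: chlorotrimethylsilane (8), C[Si](C)(C)Cl
Why: Kinetic enolisation of a methyl ketone with a single enolisable side and O-silylation should give the enol silane cleanly.

**Ring B fragment**

Step 5
Reactants: 10 2,4-dihydroxybenzaldehyde; 4 1-bromo-3-methylbut-2-ene
Product: 11 2-hydroxy-4-[(3-methylbut-2-en-1-yl)oxy]benzaldehyde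
Conditions: prenyl bromide (1.05 equiv), KHCO3, MeCN, 70 °C
Reagents that add atoms: 1-bromo-3-methylbut-2-ene (4), CC(C)=CCBr
Why: Williamson etherification with a weak base is selective for the 4-hydroxyl, because the 2-hydroxyl is hydrogen-bonded to the aldehyde and less acidic.

Step 6
Reactants: 11 2-hydroxy-4-[(3-methylbut-2-en-1-yl)oxy]benzaldehyde; 2 chloromethyl methyl ether
Product: 12 2-(methoxymethoxy)-4-[(3-methylbut-2-en-1-yl)oxy]benzaldehyde
Conditions: NaH (1.2 equiv), DMF, 0 °C; MOMCl (1.2 equiv), 0 °C → rt
Reagents that add atoms: chloromethyl methyl ether (2), COCCl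
Why: O-alkylation of the sodium phenoxide caps the chelated hydroxyl, removing the hydrogen bond that would otherwise steer the coming rearrangement towards C3.

Step 7
Reactants: 12 2-(methoxymethoxy)-4-[(3-methylbut-2-en-1-yl)oxy]benzaldehyde
Product: 13 4-hydroxy-2-(methoxymethoxy)-5-(2-methylbut-3-en-2-yl)benzaldehyde
Conditions: EtOH/H2O (4:1), 125 °C, sealed tube
Reagents that add atoms: none
Why: Water-accelerated aromatic Claisen rearrangement moves the prenyl group with allylic inversion to the less crowded ortho carbon C5 (C3 lies between two alkoxy groups), and tautomerisation gives the phenol bearing the 1,1-dimethylallyl group.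

Step 8
Reactants: 13 4-hydroxy-2-(methoxymethoxy)-5-(2-methylbut-3-en-2-yl)benzaldehyde; 2 chloromethyl methyl ether
Product: 14 2,4-bis(methoxymethoxy)-5-(2-methylbut-3-en-2-yl)benzaldehyde
Conditions: NaH (1.2 equiv), DMF, 0 °C; MOMCl (1.3 equiv), 0 °C → rt
Reagents that add atoms: chloromethyl methyl ether (2), COCCl
Why: O-alkylation of the acidic para-formyl phenoxide should proceed despite the neighbouring tertiary alkyl group.

**Union and completion**

Step 9
Reactants: 9 ({1-[2-fluoro-4,6-bis(methoxymethoxy)-3-(3-methylbut-2-en-1-yl)phenyl]ethenyl}oxy)trimethylsilane (1.0 equiv); 14 2,4-bis(methoxymethoxy)-5-(2-methylbut-3-en-2-yl)benzaldehyde (1.2 equiv)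
Product: 16 (2S)-2-[2,4-bis(methoxymethoxy)-5-(2-methylbut-3-en-2-yl)phenyl]-5,7-bis(methoxymethoxy)-8-(3-methylbut-2-en-1-yl)-2,3-dihydro-4H-chromen-4-one, via silyl aldol ether 15 (not isolated)
Conditions: (R)-2-butyl-4-(1H-indol-3-ylmethyl)-3-tosyl-1,3,2-oxazaborolidin-5-one (20 mol%), EtCN, −78 °C; then Bu4N[Ph3SiF2] (0.5 equiv), THF, −78 → 0 °C
Reagents that add atoms: none
Why: The boron Lewis acid binds the aldehyde of 14 and enol silane 9 adds through an open transition state (catalytic enantioselective Mukaiyama aldol addition) to give silyl ether 15; fluoride then removes the silyl group and the C2 alkoxide attacks C8a, ortho to the C4 ketone, with loss of fluoride (intramolecular SNAr), the liberated fluoride carrying the desilylation chain so that Me3SiF is the only by-product. The closest known reaction is the two-stage Mukaiyama aldol–cyclisation route from Danishefsky-type dienes and aldehydes to 2,3-dihydro-4H-pyran-4-ones, here with the aromatic C4a=C8a bond as the second alkene and fluoride in place of methoxide as leaving group. Ring C closes by 6-exo-trig addition–elimination at C8a through a Meisenheimer intermediate whose charge rests on C4a (acyl), C6 and C8, none of which carries an oxygen donor. The C2 stereocentre is set in the aldol stage by the chiral catalyst, which shields one face of the bound aldehyde so that addition occurs on the Si face and gives (S); the C2–O bond is not broken afterwards. The step needs enantiofacial control (catalyst), ring closure faster than retro-aldol cleavage or elimination of the alkoxide (low temperature, enol silane as limiting partner so that no free enolate remains), and regiocontrol between the two ortho positions of the ketone, which is secured because only C8a bears a leaving group.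

Step 10
Reactants: 16 (2S)-2-[2,4-bis(methoxymethoxy)-5-(2-methylbut-3-en-2-yl)phenyl]-5,7-bis(methoxymethoxy)-8-(3-methylbut-2-en-1-yl)-2,3-dihydro-4H-chromen-4-one
Product: 17 (2S)-2-[2,4-dihydroxy-5-(2-methylbut-3-en-2-yl)phenyl]-5,7-dihydroxy-8-(3-methylbut-2-en-1-yl)-2,3-dihydro-4H-chromen-4-one (AChE-IN-17)
Conditions: 3 M aq HCl/MeOH (1:5), 45 °C, monitored closely and stopped at full conversion
Reagents that add atoms: none
Why: Acid-catalysed acetal exchange with methanol should cleave the four aryl MOM ethers without touching C2, since flavanone racemisation needs base-induced ring opening, while the mild temperature limits acid-induced cyclisation of the two allylic side chains onto neighbouring phenols.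

**Compound list**

1 | 5-fluorobenzene-1,3-diol | Oc1cc(O)cc(F)c1 | starting material
2 | chloromethyl methyl ether | COCCl | starting material
3 | 1-fluoro-3,5-bis(methoxymethoxy)benzene | COCOc1cc(F)cc(OCOC)c1 | intermediate
4 | 1-bromo-3-methylbut-2-ene | CC(C)=CCBr | starting material
5 | 1-fluoro-3,5-bis(methoxymethoxy)-2-(3-methylbut-2-en-1-yl)benzene | COCOc1cc(OCOC)c(CC=C(C)C)c(F)c1 | intermediate
6 | N-methoxy-N-methylacetamide | CC(=O)N(C)OC | starting material
7 | 1-[2-fluoro-4,6-bis(methoxymethoxy)-3-(3-methylbut-2-en-1-yl)phenyl]ethan-1-one | CC(=O)c1c(OCOC)cc(OCOC)c(CC=C(C)C)c1F | intermediate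
8 | chlorotrimethylsilane | C[Si](C)(C)Cl | starting material
9 | ({1-[2-fluoro-4,6-bis(methoxymethoxy)-3-(3-methylbut-2-en-1-yl)phenyl]ethenyl}oxy)trimethylsilane | C=C(O[Si](C)(C)C)c1c(OCOC)cc(OCOC)c(CC=C(C)C)c1F | intermediate
10 | 2,4-dihydroxybenzaldehyde | O=Cc1ccc(O)cc1O | starting material
11 | 2-hydroxy-4-[(3-methylbut-2-en-1-yl)oxy]benzaldehyde | O=Cc1ccc(OCC=C(C)C)cc1O | intermediate
12 | 2-(methoxymethoxy)-4-[(3-methylbut-2-en-1-yl)oxy]benzaldehyde | O=Cc1ccc(OCC=C(C)C)cc1OCOC | intermediate
13 | 4-hydroxy-2-(methoxymethoxy)-5-(2-methylbut-3-en-2-yl)benzaldehyde | O=Cc1cc(C(C)(C)C=C)c(O)cc1OCOC | intermediate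
14 | 2,4-bis(methoxymethoxy)-5-(2-methylbut-3-en-2-yl)benzaldehyde | O=Cc1cc(C(C)(C)C=C)c(OCOC)cc1OCOC | intermediate
15 | (3S)-3-[2,4-bis(methoxymethoxy)-5-(2-methylbut-3-en-2-yl)phenyl]-1-[2-fluoro-4,6-bis(methoxymethoxy)-3-(3-methylbut-2-en-1-yl)phenyl]-3-[(trimethylsilyl)oxy]propan-1-one | C=CC(C)(C)c1cc([C@H](CC(=O)c2c(OCOC)cc(OCOC)c(CC=C(C)C)c2F)O[Si](C)(C)C)c(OCOC)cc1OCOC | intermediate
16 | (2S)-2-[2,4-bis(methoxymethoxy)-5-(2-methylbut-3-en-2-yl)phenyl]-5,7-bis(methoxymethoxy)-8-(3-methylbut-2-en-1-yl)-2,3-dihydro-4H-chromen-4-one | C=CC(C)(C)c1cc([C@@H]2CC(=O)c3c(OCOC)cc(OCOC)c(CC=C(C)C)c3O2)c(OCOC)cc1OCOC | intermediate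
17 | (2S)-2-[2,4-dihydroxy-5-(2-methylbut-3-en-2-yl)phenyl]-5,7-dihydroxy-8-(3-methylbut-2-en-1-yl)-2,3-dihydro-4H-chromen-4-one | C=CC(C)(C)c1cc([C@@H]2CC(=O)c3c(O)cc(O)c(CC=C(C)C)c3O2)c(O)cc1O | target

**Summary**

Total step count: 10. Longest linear sequence: 6 steps (1→2→3→4→9→10, or 5→6→7→8→9→10).

Steps most likely to fail:

Step 9. The electron-rich, ortho-alkoxylated aldehyde may add slowly. The free alkoxide may fragment back to enolate and aldehyde (retro-aldol) before ring closure, which would erode enantiomeric purity, or eliminate to the chalcone. The fallback sets out from 7 and 14 and comes back at 16, making the two bonds in two separate operations under metal control. Ketone 7 would be enolised with B-chlorodiisopinocampheylborane (the antipode that directs Si-face addition) and Et3N in Et2O and added to 14 at −78 °C. Work-up with diethanolamine should give (3S)-3-[2,4-bis(methoxymethoxy)-5-(2-methylbut-3-en-2-yl)phenyl]-1-[2-fluoro-4,6-bis(methoxymethoxy)-3-(3-methylbut-2-en-1-yl)phenyl]-3-hydroxypropan-1-one F1. Its lithium alkoxide (LiHMDS, 1.0 equiv, THF/DMPU, −78 °C → rt) should then close ring C by SNAr with loss of LiF, a lithium aldolate being far slower to fragment than the ammonium alkoxide of the main route.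

Step 7. The rearrangement may go to C3, continue to abnormal-Claisen products, cyclise the ortho-allyl phenol to a dihydrobenzofuran, or lose the prenyl group. The fallback sets out from 10 and comes back at 14, making the quaternary benzylic carbon by cross-coupling instead of a sigmatropic shift. Bromination of 10 (Br2, AcOH) should give 5-bromo-2,4-dihydroxybenzaldehyde F5, and MOMCl/NaH then 5-bromo-2,4-bis(methoxymethoxy)benzaldehyde F6. A γ-selective Suzuki–Miyaura coupling of F6 with 4,4,5,5-tetramethyl-2-(3-methylbut-2-en-1-yl)-1,3,2-dioxaborolane (Pd(OAc)2, 1,1'-bis(di-tert-butylphosphino)ferrocene, K3PO4, THF/H2O, 60 °C) should deliver 14 directly.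

Step 2. Metalation may occur between the two MOM ethers (coordination control) instead of next to fluorine, and the ortho-fluoroaryllithium may lose LiF. The fallback sets out from 3 and comes back at 7, blocking the unwanted site first. Treatment of 3 with n-BuLi/TMEDA and then Me3SiCl should give [4-fluoro-2,6-bis(methoxymethoxy)phenyl]trimethylsilane F2. The two LDA-mediated functionalisations of steps 2 and 3 would then be run on the blocked arene, giving [4-fluoro-2,6-bis(methoxymethoxy)-3-(3-methylbut-2-en-1-yl)phenyl]trimethylsilane F3 and then 1-[2-fluoro-4,6-bis(methoxymethoxy)-3-(3-methylbut-2-en-1-yl)-5-(trimethylsilyl)phenyl]ethan-1-one F4. Fluoride-mediated protodesilylation (Bu4NF, wet THF, 50 °C) of the silane flanked by two alkoxy groups should return 7.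

Further compounds
F1 | step 9 | (3S)-3-[2,4-bis(methoxymethoxy)-5-(2-methylbut-3-en-2-yl)phenyl]-1-[2-fluoro-4,6-bis(methoxymethoxy)-3-(3-methylbut-2-en-1-yl)phenyl]-3-hydroxypropan-1-one | C=CC(C)(C)c1cc([C@@H](O)CC(=O)c2c(OCOC)cc(OCOC)c(CC=C(C)C)c2F)c(OCOC)cc1OCOC
F2 | step 2 | [4-fluoro-2,6-bis(methoxymethoxy)phenyl]trimethylsilane | COCOc1cc(F)cc(OCOC)c1[Si](C)(C)C
F3 | step 2 | [4-fluoro-2,6-bis(methoxymethoxy)-3-(3-methylbut-2-en-1-yl)phenyl]trimethylsilane | COCOc1c([Si](C)(C)C)c(OCOC)c(CC=C(C)C)c(F)c1
F4 | step 2 | 1-[2-fluoro-4,6-bis(methoxymethoxy)-3-(3-methylbut-2-en-1-yl)-5-(trimethylsilyl)phenyl]ethan-1-one | CC(=O)c1c(OCOC)c([Si](C)(C)C)c(OCOC)c(CC=C(C)C)c1F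
F5 | step 7 | 5-bromo-2,4-dihydroxybenzaldehyde | O=Cc1cc(Br)c(O)cc1O
F6 | step 7 | 5-bromo-2,4-bis(methoxymethoxy)benzaldehyde | O=Cc1cc(Br)c(OCOC)cc1OCOC
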